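**Strategy.** Numbering the oxolane O1, C2 (aryl), C3 (CH2O-acyl), C4 (benzyl), C5, the route rests on the C4–CH2Ar disconnection. The key step exploits the 1,4-dioxygenated chain C5–C4–C3–CH2O: it is a reduced succinaldehydic acid and is carried as a temporary butenolide ring, (5S)-5-(d-menthyloxy)furan-2(5H)-one, in which C5 is the lactone carbonyl, the CH2O carbon the acetal carbon and C4 the enolate carbon. In one flask a lithiated aryl dithiane (masked C2) adds to C3 anti to the acetal and the enolate is benzylated at C4, giving a trans lactone diad. Reduction and ring switch to the oxolane turn it into the 3,4-cis diad; acid cyclisation sets C2.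

Key step: step 3

Assumption: (5S)-5-(d-menthyloxy)furan-2(5H)-one and (R)-2-methylbutanoic acid are bought as single enantiomers; d-menthyl = (1S,2R,5S)-5-methyl-2-(propan-2-yl)cyclohexyl. The target is the (R)-2-methylbutanoate of the (2R,3S,4S) oxolane, i.e. of (−)-lariciresinol.

**Step 1**
Reactants: 1 4-(benzyloxy)-3-methoxybenzaldehyde; 2 propane-1,3-dithiol
Product: 3 2-[4-(benzyloxy)-3-methoxyphenyl]-1,3-dithiane
Conditions: BF3·OEt2 (cat.), CH2Cl2, 0 °C → rt
Reagents that add atoms: none
Why: Lewis-acid-catalysed dithioacetalisation of an aromatic aldehyde (precursor for Corey–Seebach umpolung) is routine and should leave the benzyl ether untouched.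

**Step 2**
Reactants: 4 [4-(benzyloxy)-3-methoxyphenyl]methanol
Product: 5 1-(benzyloxy)-4-(bromomethyl)-2-methoxybenzene
Conditions: PBr3, Et2O, 0 °C; used fresh
Reagents that add atoms: phosphorus tribromide, BrP(Br)Br
Why: Bromination of an electron-rich benzylic alcohol with PBr3 through its phosphite ester (nucleophilic substitution) should be fast and clean at 0 °C.

**Step 3**
Reactants: 3 2-[4-(benzyloxy)-3-methoxyphenyl]-1,3-dithiane; 6 (5S)-5-(d-menthyloxy)furan-2(5H)-one; 5 1-(benzyloxy)-4-(bromomethyl)-2-methoxybenzene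
Product: 9 (3S,4S,5S)-3-[4-(benzyloxy)-3-methoxybenzyl]-4-{2-[4-(benzyloxy)-3-methoxyphenyl]-1,3-dithian-2-yl}-5-(d-menthyloxy)dihydrofuran-2(3H)-one, via 2-lithio-2-aryl-1,3-dithiane 7 (not isolated), via lithium lactone enolate 8 (not isolated)
Conditions: n-BuLi, THF, −78 → −20 °C; then 6, −78 °C; then 5, DMPU, −78 °C → rt
Reagents that add atoms: none
Why: n-BuLi deprotonates C2 of dithiane 3 to the sulfur-stabilised benzylic anion 7, which adds in conjugate fashion to butenolide 6; the resulting lithium enolate 8 is then C-alkylated in an SN2 reaction by benzylic bromide 5, and this alkylation forms the bond between the future oxolane C4 and the benzylic CH2 of the target. The closest known reaction type is the tandem Michael addition–enolate alkylation (three-component coupling) of lithiated dithioacetals with 5-alkoxyfuran-2(5H)-ones. No ring is closed; the butenolide ring is only a temporary template that is opened later. The new stereocentre at lactone C4 (future oxolane C3) is controlled by the acetal stereocentre C5, the anion entering anti to the menthyloxy group, and the new stereocentre at lactone C3 (future oxolane C4) is controlled by the bulky dithianyl group just installed, the bromide entering anti to it, so the trans,trans lactone should result. The step needs 1,4- over 1,2-addition, which the soft, hindered aryl-dithianyl anion and the γ-alkoxy butenolide secure, and C- over O-alkylation without proton transfer, which the reactive benzylic bromide and DMPU as cosolvent favour.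

**Step 4**
Reactants: 9 three-component adduct
Product: 10 (3S,4S,5S)-4-[4-(benzyloxy)-3-methoxybenzoyl]-3-[4-(benzyloxy)-3-methoxybenzyl]-5-(d-menthyloxy)dihydrofuran-2(3H)-one
Conditions: HgO, BF3·OEt2, THF/H2O (85:15), rt
Reagents that add atoms: water, O
Why: Thiophile-assisted hydrolysis of the dithioacetal (HgO/BF3 unmasking of a Corey–Seebach adduct) should free the aryl ketone, while the acylal-type menthyl acetal, deactivated by the ring acyloxy oxygen, and the two lactone stereocentres, already in the stable trans,trans arrangement, should survive.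

**Step 5**
Reactants: 10 keto lactone
Product: 11 (2S,3S)-2-[4-(benzyloxy)-3-methoxybenzyl]-3-{[4-(benzyloxy)-3-methoxyphenyl](hydroxy)methyl}butane-1,4-diol (both carbinol epimers)
Conditions: LiAlH4 (excess), THF, 0 °C → rt; aqueous NaOH work-up
Reagents that add atoms: none
Why: Hydride reduction with LiAlH4 should take the ketone to the benzylic alcohol and the γ-alkoxy lactone, a masked succinaldehydic acid, to the 1,4-diol with release of menthol; the carbinol centre forms as an epimer mixture that the next step erases, and the two backbone stereocentres are not touched.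

**Step 6**
Reactants: 11 triol
Product: 12 {(2R,3S,4S)-4-[4-(benzyloxy)-3-methoxybenzyl]-2-[4-(benzyloxy)-3-methoxyphenyl]oxolan-3-yl}methanol
Conditions: camphor-10-sulfonic acid (cat.), CH2Cl2, 0 °C → rt
Reagents that add atoms: none
Why: Acid-catalysed cyclodehydration (SN1 etherification) through the p-alkoxybenzyl cation common to both carbinol epimers should close the oxolane by 5-exo attack of the primary alcohol on the C4 side (the other primary alcohol could only give an oxetane), and C2 is set trans to the C3 hydroxymethyl group under thermodynamic control because the benzylic ether re-ionises reversibly.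

**Step 7**
Reactants: 12 dibenzyl oxolane alcohol; 13 (R)-2-methylbutanoic acid
Product: 14 {(2R,3S,4S)-4-[4-(benzyloxy)-3-methoxybenzyl]-2-[4-(benzyloxy)-3-methoxyphenyl]oxolan-3-yl}methyl (2R)-2-methylbutanoate
Conditions: DCC, DMAP (cat.), CH2Cl2, 0 °C → rt
Reagents that add atoms: none
Why: Steglich esterification of the only free hydroxyl group should be clean, and the α-stereocentre of a simple alkanoic acid is not prone to ketene or enolate formation under these mild conditions.

**Step 8**
Reactants: 14 dibenzyl ester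
Product: 15 {(2R,3S,4S)-2-(4-hydroxy-3-methoxyphenyl)-4-(4-hydroxy-3-methoxybenzyl)oxolan-3-yl}methyl (2R)-2-methylbutanoate
Conditions: H2 (1 atm), 10% Pd/C, EtOAc, rt, stopped at full conversion
Reagents that add atoms: none
Why: Catalytic hydrogenolysis of the two aryl benzyl ethers should be much faster under neutral conditions than cleavage of the cyclic benzylic C2–O1 ether or of the ester, so both phenols are unveiled without touching a stereocentre.

**Compound list**
1 | 4-(benzyloxy)-3-methoxybenzaldehyde | O=Cc1ccc(OCc2ccccc2)c(OC)c1 | starting material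
2 | propane-1,3-dithiol | SCCCS | starting material
3 | 2-[4-(benzyloxy)-3-methoxyphenyl]-1,3-dithiane | S1CCCSC1c1ccc(OCc2ccccc2)c(OC)c1 | intermediate
4 | [4-(benzyloxy)-3-methoxyphenyl]methanol | OCc1ccc(OCc2ccccc2)c(OC)c1 | starting material
5 | 1-(benzyloxy)-4-(bromomethyl)-2-methoxybenzene | BrCc1ccc(OCc2ccccc2)c(OC)c1 | intermediate
6 | (5S)-5-{[(1S,2R,5S)-5-methyl-2-(propan-2-yl)cyclohexyl]oxy}furan-2(5H)-one | O=C1C=C[C@@H](O[C@H]2C[C@@H](C)CC[C@@H]2C(C)C)O1 | starting material
7 | 2-lithio-2-[4-(benzyloxy)-3-methoxyphenyl]-1,3-dithiane (not isolated) | [Li]C1(c2ccc(OCc3ccccc3)c(OC)c2)SCCCS1 | intermediate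
8 | lithium enolate of (4S,5S)-4-{2-[4-(benzyloxy)-3-methoxyphenyl]-1,3-dithian-2-yl}-5-(d-menthyloxy)dihydrofuran-2(3H)-one (not isolated) | [Li]OC1=C[C@H](C2(c3ccc(OCc4ccccc4)c(OC)c3)SCCCS2)[C@@H](O[C@H]2C[C@@H](C)CC[C@@H]2C(C)C)O1 | intermediate
9 | (3S,4S,5S)-3-[4-(benzyloxy)-3-methoxybenzyl]-4-{2-[4-(benzyloxy)-3-methoxyphenyl]-1,3-dithian-2-yl}-5-(d-menthyloxy)dihydrofuran-2(3H)-one | O=C1[C@@H](Cc2ccc(OCc3ccccc3)c(OC)c2)[C@H](C2(c3ccc(OCc4ccccc4)c(OC)c3)SCCCS2)[C@@H](O[C@H]2C[C@@H](C)CC[C@@H]2C(C)C)O1 | intermediate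
10 | (3S,4S,5S)-4-[4-(benzyloxy)-3-methoxybenzoyl]-3-[4-(benzyloxy)-3-methoxybenzyl]-5-(d-menthyloxy)dihydrofuran-2(3H)-one | O=C1[C@@H](Cc2ccc(OCc3ccccc3)c(OC)c2)[C@H](C(=O)c2ccc(OCc3ccccc3)c(OC)c2)[C@@H](O[C@H]2C[C@@H](C)CC[C@@H]2C(C)C)O1 | intermediate
11 | (2S,3S)-2-[4-(benzyloxy)-3-methoxybenzyl]-3-{[4-(benzyloxy)-3-methoxyphenyl](hydroxy)methyl}butane-1,4-diol, both carbinol epimers | OC[C@@H](Cc1ccc(OCc2ccccc2)c(OC)c1)[C@H](C(O)c1ccc(OCc2ccccc2)c(OC)c1)CO | intermediate
12 | {(2R,3S,4S)-4-[4-(benzyloxy)-3-methoxybenzyl]-2-[4-(benzyloxy)-3-methoxyphenyl]oxolan-3-yl}methanol | OC[C@@H]1[C@H](Cc2ccc(OCc3ccccc3)c(OC)c2)CO[C@H]1c1ccc(OCc2ccccc2)c(OC)c1 | intermediate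
13 | (R)-2-methylbutanoic acid | CC[C@@H](C)C(=O)O | starting material
14 | {(2R,3S,4S)-4-[4-(benzyloxy)-3-methoxybenzyl]-2-[4-(benzyloxy)-3-methoxyphenyl]oxolan-3-yl}methyl (2R)-2-methylbutanoate | CC[C@@H](C)C(=O)OC[C@@H]1[C@H](Cc2ccc(OCc3ccccc3)c(OC)c2)CO[C@H]1c1ccc(OCc2ccccc2)c(OC)c1 | intermediate
15 | {(2R,3S,4S)-2-(4-hydroxy-3-methoxyphenyl)-4-(4-hydroxy-3-methoxybenzyl)oxolan-3-yl}methyl (2R)-2-methylbutanoate | CC[C@@H](C)C(=O)OC[C@@H]1[C@H](Cc2ccc(O)c(OC)c2)CO[C@H]1c1ccc(O)c(OC)c1 | target

**Step count.** Total: 8 steps. Longest linear sequence: 7 steps (1, 3, 4, 5, 6, 7, 8).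

**Steps most likely to fail**

Step 3. C-alkylation of the hindered lithium enolate 8 may be slow. Proton transfer, O-alkylation or decay of the electron-rich bromide 5 could then compete, leaving only the Michael adduct. The fallback sets out from 1, 3 and 6 and comes back at 11; it exchanges the roles of the two aryl carbons. Anion 7 is added to 6 as before, but the enolate is trapped with aldehyde 1 in an aldol addition, which is faster than alkylation. This should give (3R,4S,5S)-3-{[4-(benzyloxy)-3-methoxyphenyl](hydroxy)methyl}-4-{2-[4-(benzyloxy)-3-methoxyphenyl]-1,3-dithian-2-yl}-5-(d-menthyloxy)dihydrofuran-2(3H)-one F1. Here the dithianyl carbon is the future benzylic CH2, still joined to oxolane C4 by the conjugate addition, and the aldehyde carbon is the future C2. Desulfurisation with nickel boride made in the flask (NiCl2·6H2O, NaBH4, MeOH/THF, 0 °C) should give (3R,4S,5S)-4-[4-(benzyloxy)-3-methoxybenzyl]-3-{[4-(benzyloxy)-3-methoxyphenyl](hydroxy)methyl}-5-(d-menthyloxy)dihydrofuran-2(3H)-one F2. LiAlH4 in THF should then reduce F2 to triol 11. The same enantiomer of 6 serves, because the backbone of 11 is pseudo-C2-symmetric.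

Step 6. The benzylic cation may be intercepted by the electron-rich benzyl ring (Friedel–Crafts closure to an aryltetralin), or equilibration to the 2,3-trans oxolane may be incomplete. The fallback sets out from 9 and comes back at 12; it replaces the acid-mediated dehydration by an oxidative C–H etherification under buffered, non-acidic conditions. Nickel boride (NiCl2·6H2O, NaBH4, MeOH/THF) should desulfurise 9 to (3S,4S,5S)-3,4-bis[4-(benzyloxy)-3-methoxybenzyl]-5-(d-menthyloxy)dihydrofuran-2(3H)-one F3. LiAlH4 should give the C2-symmetric (2S,3S)-2,3-bis[4-(benzyloxy)-3-methoxybenzyl]butane-1,4-diol F4. DDQ (one equivalent, CH2Cl2/pH 7 buffer, 0 °C) should abstract a benzylic hydride, and the 1,4-related hydroxyl group should trap the cation to give 12. Owing to the C2 symmetry of F4, attack at either benzylic position leads to the same oxolane.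

Step 4. The menthyl acetal may be lost, the lactone may open by β-elimination through the enol of the new ketone, or the electron-rich rings may be mercurated. The fallback sets out from 9 and comes back at 11; it reduces before unmasking. LiAlH4 in THF should convert 9 into (2S,3S)-2-[4-(benzyloxy)-3-methoxybenzyl]-3-{2-[4-(benzyloxy)-3-methoxyphenyl]-1,3-dithian-2-yl}butane-1,4-diol F5. Alkylative hydrolysis (MeI, CaCO3, MeCN/H2O, 50 °C) should give (2S,3S)-3-[4-(benzyloxy)-3-methoxybenzyl]-1-[4-(benzyloxy)-3-methoxyphenyl]-4-hydroxy-2-(hydroxymethyl)butan-1-one F6, in equilibrium with its cyclic hemiketal. NaBH4 in MeOH should reduce F6 to triol 11.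

**Further compounds**
F1 | step 3 | (3R,4S,5S)-3-{[4-(benzyloxy)-3-methoxyphenyl](hydroxy)methyl}-4-{2-[4-(benzyloxy)-3-methoxyphenyl]-1,3-dithian-2-yl}-5-(d-menthyloxy)dihydrofuran-2(3H)-one | O=C1[C@@H](C(O)c2ccc(OCc3ccccc3)c(OC)c2)[C@H](C2(c3ccc(OCc4ccccc4)c(OC)c3)SCCCS2)[C@@H](O[C@H]2C[C@@H](C)CC[C@@H]2C(C)C)O1
F2 | step 3 | (3R,4S,5S)-4-[4-(benzyloxy)-3-methoxybenzyl]-3-{[4-(benzyloxy)-3-methoxyphenyl](hydroxy)methyl}-5-(d-menthyloxy)dihydrofuran-2(3H)-one | O=C1[C@@H](C(O)c2ccc(OCc3ccccc3)c(OC)c2)[C@H](Cc2ccc(OCc3ccccc3)c(OC)c2)[C@@H](O[C@H]2C[C@@H](C)CC[C@@H]2C(C)C)O1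
F3 | step 6 | (3S,4S,5S)-3,4-bis[4-(benzyloxy)-3-methoxybenzyl]-5-(d-menthyloxy)dihydrofuran-2(3H)-one | O=C1[C@@H](Cc2ccc(OCc3ccccc3)c(OC)c2)[C@H](Cc2ccc(OCc3ccccc3)c(OC)c2)[C@@H](O[C@H]2C[C@@H](C)CC[C@@H]2C(C)C)O1
F4 | step 6 | (2S,3S)-2,3-bis[4-(benzyloxy)-3-methoxybenzyl]butane-1,4-diol | OC[C@@H](Cc1ccc(OCc2ccccc2)c(OC)c1)[C@H](Cc1ccc(OCc2ccccc2)c(OC)c1)CO
F5 | step 4 | (2S,3S)-2-[4-(benzyloxy)-3-methoxybenzyl]-3-{2-[4-(benzyloxy)-3-methoxyphenyl]-1,3-dithian-2-yl}butane-1,4-diol | OC[C@@H](Cc1ccc(OCc2ccccc2)c(OC)c1)[C@H](C1(c2ccc(OCc3ccccc3)c(OC)c2)SCCCS1)CO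
F6 | step 4 | (2S,3S)-3-[4-(benzyloxy)-3-methoxybenzyl]-1-[4-(benzyloxy)-3-methoxyphenyl]-4-hydroxy-2-(hydroxymethyl)butan-1-one | OC[C@@H](Cc1ccc(OCc2ccccc2)c(OC)c1)[C@H](C(=O)c1ccc(OCc2ccccc2)c(OC)c1)CO
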